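The readings are calculated with made-up constants; scatter was added.

The grey run's substrate reading at 10.0 min puts its half-life at 7.50 min, while its product readings at 20.0 min and 30.0 min, drawn back in a straight line, reach zero at 13.7 min, an induction period longer than that half-life.

| flask | substrate | reagent | remark | time |
|---|---|---|---|---|
| grey | 46 mM | 55.2 mM | run made earlier |  |
| amber | 46 mM | 28 mM | run made earlier |  |
| violet | 46 mM | 41 mM | run made earlier |  |
| ochre | 23 mM | 55.2 mM | run made earlier |  |
| noon | 46 mM (fed, over 30 min) | 55.2 mM | all else is in the flask from the start; the feed brings no volume worth counting | 40 min |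
| winter | 46 mM | 55.2 mM (fed, over 30 min) | all else is in the flask from the start; the feed brings no volume worth counting | 40 min |
| spring | 46 mM | 55.2 mM | everything together at the start | 40 min |
| dusk | 46 mM | 55.2 mM (in portions, 2, over 30 min) | first portion at the start, last at 30 min | 40 min |

| run | time / min | product / % | substrate / % |
|---|---|---|---|
| grey | 10.0 | 0.6 | 39.7 |
| grey | 20.0 | 3.2 | 22.4 |
| grey | 30.0 | 8.3 | 13.4 |
| grey | 40.0 | 13.6 | 8.5 |
| amber | 5.00 | 0 | 63.7 |
| amber | 15.0 | 0.6 | 32.2 |
| amber | 25.0 | 2.4 | 17.8 |
| amber | 40.0 | 4.9 | 7.1 |
| violet | 5.00 | 0 | 61.8 |
| violet | 15.0 | 1.4 | 30.2 |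
| violet | 25.0 | 3.6 | 17.5 |
| violet | 40.0 | 8.9 | 8.2 |
| ochre | 10.0 | 1.4 | 40.3 |
| ochre | 20.0 | 3.7 | 23.1 |
| ochre | 30.0 | 10.7 | 14.9 |
| ochre | 40.0 | 16.2 | 8.8 |

(each reading ± 0.5 percentage points)

- what was read earlier has a scatter of 0.5 percentage points, one standard deviation
- a reading of substrate is of its free form alone

* which flask leads in amount of product, in percent of the substrate charged ("all alike" within 1.5 percentage points) (noon / winter / spring / dusk / all alike)
* how much product is there at the end, in percent of the substrate charged: noon
* how much product is there at the end, in percent of the substrate charged: winter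
* how much product is there at the end, in percent of the substrate charged: spring
* how much product is there at the end, in percent of the substrate charged: dusk

On the first rung stands the loss of substrate. Ochre, with half the substrate of grey, keeps 40.3 % at 10.0 min against grey's 39.7 %. Amber, with about half the reagent of grey, holds 7.1 % at 40.0 min against grey's 8.5 %. So this loss reads as first order in substrate, and reagent shows little in it. The induction period is the next rung, and I take it as the crossing: before it, at 10.0 min, grey reads 0.6 % product, and after it product climbs at a pace that follows the reagent. The last rung is the run itself. At 40.0 min grey shows 13.6 % product and 8.5 % substrate, so 77.9 % of the charge stands in unseen forms. Amber has 4.9 % product where grey has 13.6 %, which gives the apparent reagent order, the logarithm of the product ratio at equal time and equal substrate charge over the logarithm of the reagent ratio: 1.50, a reading with the scatter of those two values.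

Spring repeats the recipe of grey, so I take 13.6 % for it. The first portion in dusk is half the charge, so I scale grey's 8.3 % at 30.0 min by one half to that order, which gives 2.93 %. I then add grey's later gain of 5.3 percentage points, taking the last portion to restore grey's pace, and reach 8.23 %, which is less than spring. The forecast, noting “Most of it sits in an unseen intermediate”, puts spring first, with noon at 6 %, winter at 9.8 %, spring at 13.6 % and dusk at 7.9 %, a little below my figure.

The flasks give 13.5 % in spring, which leads, then 10.3 % in winter, 8.25 % in dusk and 6.69 % in noon.

    substrate → intermediate A (k = 0.00120 /s)
    substrate + reagent ⇌ intermediate B (K = 7.40 /M, k = 0.0180 /M/s)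
    reagent + intermediate A ⇌ intermediate C (K = 41.0 /M, k = 0.00650 /M/s)
    reagent + intermediate C → product (k = 0.0180 /M/s)

At 40.0 min spring holds 59.9 % as intermediate A against 13.5 % as product. The order 1.50 put dusk at 2.93 % by 30.0 min, and just before its last addition dusk holds 2.74 %. Carried from noon's 6.69 % to its neighbour charged with 220 mM of reagent, the same order reckons 53.5 %, and that neighbour holds 26.0 %.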